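**Retrosynthetic overview**

1. Target 19 ⇐ 17: the C-4 methylthio group is ionised by a silver salt and methanol adds to the aryloxycarbenium ion trans to the C-6 allyl group. Both C-4 epimers of 17 converge, so C-4 is set from C-6.
2. Cyclohexenone ring (the only ring made; the arene is bought as 3,4-dimethoxyphenol) ⇐ acyclic thioester 15 + Ph3P=CH2. C-acylation gives keto ylide 16, whose intramolecular Wittig olefination of the methyl ester closes the ring at the C-2=C-3 double bond.
3. Enabling feature: C-1, C-2 and C-3 of the ring form a vinylogous ester, O=C1–C2H=C3(OMe). C-3 is at the carboxylic acid oxidation level and already carries its methoxy group, so it enters as a methyl ester carbonyl; C-2 is a lone CH next to the ketone, so it enters as an acyl-stabilised ylide carbon; the quaternary, non-enolisable C-4 with two heteroatoms activates that ester.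
4. 15 ⇐ Evans allylation (sets C-6) of imide 12 ⇐ Michael addition of O,S-acetal ester 8 to N-acryloyl oxazolidinone 11; 8 ⇐ phenol 5 (aromatic Claisen rearrangement) + chloro sulfide 7.

Key step: step 9

Remark on the chemistry: the target is read as (4R,6S) in cyclohexenone numbering, with aryloxy and C-6 allyl cis; compounds 12 and 14 to 17 are carried as mixtures of both configurations at the O,S-ketal carbon, because that centre is re-formed in step 10.

**Route**

Step 1
Reactants: 1 3,4-dimethoxyphenol; 2 allyl bromide
Product: 3 4-(allyloxy)-1,2-dimethoxybenzene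
Conditions: K2CO3, acetone, reflux
Reagents that add atoms: none
Why: Williamson ether synthesis of a phenoxide with a primary allylic bromide is O-selective under these conditions.

Step 2
Reactants: 3 4-(allyloxy)-1,2-dimethoxybenzene
Product: 5 2-allyl-4,5-dimethoxyphenol, via Claisen dienone 4 (not isolated)
Conditions: N,N-diethylaniline, 190–200 °C
Reagents that add atoms: none
Why: Aromatic Claisen rearrangement should deliver the allyl group to the unhindered ortho carbon (the other ortho position is flanked by a methoxy group), and dienone 4 tautomerises to the phenol.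

Step 3
Reactants: 6 methyl 2-(methylthio)acetate
Product: 7 methyl 2-chloro-2-(methylthio)acetate (racemic)
Conditions: N-chlorosuccinimide, CCl4, 0 °C to rt; used crude
Reagents that add atoms: N-chlorosuccinimide, O=C1CCC(=O)N1Cl
Why: Pummerer-type α-chlorination of a sulfide through the chlorosulfonium ion takes place at the carbon between sulfur and the ester and is the standard entry to α-chloro-α-thio esters.

Step 4
Reactants: 5 2-allyl-4,5-dimethoxyphenol; 7 methyl 2-chloro-2-(methylthio)acetate
Product: 8 methyl 2-(2-allyl-4,5-dimethoxyphenoxy)-2-(methylthio)acetate (racemic)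
Conditions: NaH, THF, 0 °C; then 7, 0 °C to rt
Reagents that add atoms: none
Why: The sodium phenoxide displaces chloride from the α-chloro sulfide through the sulfur-stabilised cation, as in the formation of methylthiomethyl ethers, and the basic medium should keep the electron-rich ring from C-alkylation; the stereocentre is lost on enolisation in step 6.

Step 5
Reactants: 9 (S)-4-benzyloxazolidin-2-one; 10 acryloyl chloride
Product: 11 (S)-3-acryloyl-4-benzyloxazolidin-2-one
Conditions: n-BuLi, THF, −78 °C; then acryloyl chloride, −78 °C to 0 °C
Reagents that add atoms: none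
Why: N-acylation of the lithiated oxazolidinone with an acid chloride at low temperature is the standard preparation of N-enoyl auxiliaries.

Step 6
Reactants: 8 methyl 2-(2-allyl-4,5-dimethoxyphenoxy)-2-(methylthio)acetate; 11 (S)-3-acryloyl-4-benzyloxazolidin-2-one
Product: 12 methyl 2-(2-allyl-4,5-dimethoxyphenoxy)-5-[(S)-4-benzyl-2-oxooxazolidin-3-yl]-2-(methylthio)-5-oxopentanoate (both configurations at C-2)
Conditions: LiN(SiMe3)2, THF, −78 °C; slow addition of 11; AcOH quench at −78 °C
Reagents that add atoms: none
Why: Michael addition of the sulfur- and ester-stabilised tertiary lithium enolate of 8 to the unsubstituted acrylimide should be fast at −78 °C, while the chelated imide enolate that results is a poor Michael donor, which limits oligomerisation; the new O,S-ketal centre forms without control, which is accepted because it is re-formed in step 10.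

Step 7
Reactants: 12 the Michael adduct; 13 allyl iodide
Product: 14 methyl (4S)-2-(2-allyl-4,5-dimethoxyphenoxy)-4-{[(S)-4-benzyl-2-oxooxazolidin-3-yl]carbonyl}-2-(methylthio)hept-6-enoate (both configurations at C-2)
Conditions: NaN(SiMe3)2, THF, −78 °C; allyl iodide, −78 °C to −45 °C
Reagents that add atoms: none
Why: Evans asymmetric alkylation: the chelated (Z)-sodium enolate is attacked by allyl iodide on the face opposite the benzyl group of the (S)-auxiliary, which sets the (S) configuration at the carbon that becomes C-6 of the ring.

Step 8
Reactants: 14 the allylated imide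
Product: 15 methyl (4S)-2-(2-allyl-4,5-dimethoxyphenoxy)-4-[(ethylthio)carbonyl]-2-(methylthio)hept-6-enoate (both configurations at C-2)
Conditions: LiSEt (from EtSH and n-BuLi), THF, 0 °C; then aq NH4Cl
Reagents that add atoms: ethanethiol, CCS
Why: Lithium ethanethiolate attacks the exocyclic imide carbonyl selectively and without epimerisation, releasing the auxiliary and giving the thioester that serves as acyl donor in step 9, while the hindered methyl ester next to the quaternary carbon should not react.

Step 9
Reactants: 15 the thioester
Product: 17 (6S)-6-allyl-4-(2-allyl-4,5-dimethoxyphenoxy)-3-methoxy-4-(methylthio)cyclohex-2-en-1-one (both configurations at C-4), via keto ylide 16 (not isolated)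
Conditions: Ph3P=CH2 (2.2 equiv, from Ph3PCH3Br and KN(SiMe3)2), THF–toluene, −78 °C to rt; filtration and solvent exchange; toluene, 110 °C
Reagents that add atoms: methylenetriphenylphosphorane, C=P(c1ccccc1)(c1ccccc1)c1ccccc1
Why: Proposed new method: the thioester C-acylates Ph3P=CH2 and the second equivalent of ylide deprotonates the acylmethylphosphonium salt to the ketone-stabilised ylide 16, whose nucleophilic carbon then adds to the neighbouring methyl ester carbonyl and, through the oxaphosphetane, expels Ph3P=O, so that the ester carbon becomes C-3 of the ring with its methoxy group retained as the enol ether. The closest known reaction type is the intramolecular Wittig olefination of ester carbonyls by stabilised ylides, which closes ester ylides of α-hydroxy esters to 4-alkoxybutenolides and 2-acyloxyphenacyl ylides to chromones; new here is the closure of a carbocycle by a keto ylide with the alkoxy group left exocyclic. The six-membered ring closes by a 6-exo-trig addition followed by syn-cycloelimination, helped by the quaternary C-4 (Thorpe–Ingold effect) and by its two electronegative substituents, which make the non-enolisable ester unusually electrophilic. No stereocentre is formed, and the C-6 centre from step 7 sits next to the ylide-delocalised carbonyl, where the CH is not acidic, in a neutral aprotic medium, so it should not epimerise. The step needs acylation at the thioester and not at the methyl ester, which the thiolate leaving group and the shielding of the ester by the quaternary carbon secure, and olefination in place of Claisen-type loss of methoxide, which the irreversible formation of the P=O bond in a non-polar solvent favours; because the enol ether oxygen comes from the ester itself, the regiochemistry of the vinylogous ester is fixed by connectivity.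

Step 10
Reactants: 17 the cyclic O,S-ketal
Product: 19 (4R,6S)-6-allyl-4-(2-allyl-4,5-dimethoxyphenoxy)-3,4-dimethoxycyclohex-2-en-1-one, via aryloxycarbenium triflate 18 (not isolated)
Conditions: AgOSO2CF3, 2,6-di-tert-butyl-4-methylpyridine, MeOH–CH2Cl2, −40 °C to 0 °C, dark
Reagents that add atoms: methanol, CO
Why: Silver-promoted solvolysis of an O,S-ketal (the reaction type used to cleave methylthiomethyl ethers): the thiophilic silver ion removes methanethiolate from either C-4 epimer to give the same aryloxycarbenium ion 18, and methanol, buffered by the hindered pyridine, should add irreversibly along the axial trajectory of the half-chair that carries the C-6 allyl group equatorial, that is trans to the allyl group, which places aryloxy and allyl cis and sets C-4 as (R).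

**Compound list**

1 | 3,4-dimethoxyphenol | COc1ccc(O)cc1OC | starting material
2 | allyl bromide | C=CCBr | starting material
3 | 4-(allyloxy)-1,2-dimethoxybenzene | C=CCOc1ccc(OC)c(OC)c1 | intermediate
4 | 6-allyl-3,4-dimethoxycyclohexa-2,4-dien-1-one (racemic, not isolated) | O=C1C=C(OC)C(OC)=CC1CC=C | intermediate
5 | 2-allyl-4,5-dimethoxyphenol | C=CCc1cc(OC)c(OC)cc1O | intermediate
6 | methyl 2-(methylthio)acetate | COC(=O)CSC | starting material
7 | methyl 2-chloro-2-(methylthio)acetate (racemic) | COC(=O)C(Cl)SC | intermediate
8 | methyl 2-(2-allyl-4,5-dimethoxyphenoxy)-2-(methylthio)acetate (racemic) | COC(=O)C(SC)Oc1cc(OC)c(OC)cc1CC=C | intermediate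
9 | (S)-4-benzyloxazolidin-2-one | O=C1N[C@@H](Cc2ccccc2)CO1 | starting material
10 | acryloyl chloride | C=CC(=O)Cl | starting material
11 | (S)-3-acryloyl-4-benzyloxazolidin-2-one | C=CC(=O)N1[C@@H](Cc2ccccc2)COC1=O | intermediate
12 | methyl 2-(2-allyl-4,5-dimethoxyphenoxy)-5-[(S)-4-benzyl-2-oxooxazolidin-3-yl]-2-(methylthio)-5-oxopentanoate (both configurations at C-2) | COC(=O)C(SC)(CCC(=O)N1[C@@H](Cc2ccccc2)COC1=O)Oc1cc(OC)c(OC)cc1CC=C | intermediate
13 | allyl iodide | C=CCI | starting material
14 | methyl (4S)-2-(2-allyl-4,5-dimethoxyphenoxy)-4-{[(S)-4-benzyl-2-oxooxazolidin-3-yl]carbonyl}-2-(methylthio)hept-6-enoate (both configurations at C-2) | COC(=O)C(SC)(C[C@H](CC=C)C(=O)N1[C@@H](Cc2ccccc2)COC1=O)Oc1cc(OC)c(OC)cc1CC=C | intermediate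
15 | methyl (4S)-2-(2-allyl-4,5-dimethoxyphenoxy)-4-[(ethylthio)carbonyl]-2-(methylthio)hept-6-enoate (both configurations at C-2) | COC(=O)C(SC)(C[C@H](CC=C)C(=O)SCC)Oc1cc(OC)c(OC)cc1CC=C | intermediate
16 | methyl (4S)-2-(2-allyl-4,5-dimethoxyphenoxy)-2-(methylthio)-4-[2-(triphenylphosphoranylidene)acetyl]hept-6-enoate (both configurations at C-2, not isolated) | COC(=O)C(SC)(C[C@H](CC=C)C(=O)C=P(c1ccccc1)(c1ccccc1)c1ccccc1)Oc1cc(OC)c(OC)cc1CC=C | intermediate
17 | (6S)-6-allyl-4-(2-allyl-4,5-dimethoxyphenoxy)-3-methoxy-4-(methylthio)cyclohex-2-en-1-one (both configurations at C-4) | C=CCc1cc(OC)c(OC)cc1OC1(SC)C[C@H](CC=C)C(=O)C=C1OC | intermediate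
18 | [(5S)-5-allyl-2-methoxy-4-oxocyclohex-2-en-1-ylidene](2-allyl-4,5-dimethoxyphenyl)oxonium triflate (not isolated) | C=CCc1cc(OC)c(OC)cc1[O+]=C1C[C@H](CC=C)C(=O)C=C1OC.[O-]S(=O)(=O)C(F)(F)F | intermediate
19 | (4R,6S)-6-allyl-4-(2-allyl-4,5-dimethoxyphenoxy)-3,4-dimethoxycyclohex-2-en-1-one | C=CCc1cc(OC)c(OC)cc1O[C@]1(OC)C[C@H](CC=C)C(=O)C=C1OC | target

**Step count and risks**

Total step count: 10. Longest linear sequence: 8 steps (steps 1, 2, 4, 6, 7, 8, 9, 10, from 1 to 19).

Steps most likely to fail:

Step 9 (proposed new method). The keto ylide may add too slowly to the hindered ester. The tetrahedral intermediate may lose methoxide in a Claisen-type acyl substitution and end as a phosphoranylidene dione. The basic ylide may deprotonate the thioester at its α-carbon, which would erode the C-6 configuration or trigger a retro-Michael cleavage. The fallback uses known chemistry and sets out from 15. Me2CuLi (Et2O, −78 °C) converts the thioester into methyl (4S)-4-acetyl-2-(2-allyl-4,5-dimethoxyphenoxy)-2-(methylthio)hept-6-enoate F1. Kinetic deprotonation of its methyl group with LiN(SiMe3)2 (THF, −78 °C to 0 °C) brings about a Dieckmann-type intramolecular Claisen condensation onto the methyl ester and gives (6S)-6-allyl-4-(2-allyl-4,5-dimethoxyphenoxy)-4-(methylthio)cyclohexane-1,3-dione F2. O-methylation with (trimethylsilyl)diazomethane in methanol–toluene should then give 17, where the fallback comes back to the route. Here the regiochemistry of enol ether formation is no longer fixed by connectivity, so the isomeric vinylogous ester would have to be separated.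

Step 10. The carbenium ion may lose a proton from C-5 and aromatise irreversibly, silver may ionise the only aryloxy-stabilised centre too slowly, or methanol may add with incomplete facial selectivity. The fallback sets out from 17 and changes the leaving group and the temperature regime. Oxidation with mCPBA (1 equiv, CH2Cl2, −78 °C; the sulfide should react far faster than the alkenes) gives (6S)-6-allyl-4-(2-allyl-4,5-dimethoxyphenoxy)-3-methoxy-4-(methylsulfinyl)cyclohex-2-en-1-one F3. Activation of this sulfoxide with Tf2O and 2,6-di-tert-butyl-4-methylpyridine in CH2Cl2 at −78 °C, in the presence of methanol, generates the same carbenium ion at a temperature where proton loss should be slow and axial capture most selective. The fallback comes back to the route at 19.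

Step 6. The N-acryloyl imide may oligomerise anionically, or the enolate may attack an imide carbonyl and transfer the acyl group. The fallback sets out from 8. Michael addition to allyl acrylate under catalytic KOC(CH3)3 in THF at 0 °C gives 5-allyl 1-methyl 2-(2-allyl-4,5-dimethoxyphenoxy)-2-(methylthio)pentanedioate F4. Deallylation with catalytic Pd(PPh3)4 and morpholine, which leaves the C-allyl groups untouched, gives 4-(2-allyl-4,5-dimethoxyphenoxy)-5-methoxy-4-(methylthio)-5-oxopentanoic acid F5. Pivaloyl chloride and Et3N convert the acid into the mixed pivalic anhydride F6, and acylation of the lithium salt of 9 with it gives 12, where the fallback comes back to the route.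

**Further compounds**

F1 | step 9 | methyl (4S)-4-acetyl-2-(2-allyl-4,5-dimethoxyphenoxy)-2-(methylthio)hept-6-enoate | COC(=O)C(SC)(C[C@H](CC=C)C(C)=O)Oc1cc(OC)c(OC)cc1CC=C
F2 | step 9 | (6S)-6-allyl-4-(2-allyl-4,5-dimethoxyphenoxy)-4-(methylthio)cyclohexane-1,3-dione | C=CCc1cc(OC)c(OC)cc1OC1(SC)C[C@H](CC=C)C(=O)CC1=O
F3 | step 10 | (6S)-6-allyl-4-(2-allyl-4,5-dimethoxyphenoxy)-3-methoxy-4-(methylsulfinyl)cyclohex-2-en-1-one | C=CCc1cc(OC)c(OC)cc1OC1(S(C)=O)C[C@H](CC=C)C(=O)C=C1OC
F4 | step 6 | 5-allyl 1-methyl 2-(2-allyl-4,5-dimethoxyphenoxy)-2-(methylthio)pentanedioate | COC(=O)C(SC)(CCC(=O)OCC=C)Oc1cc(OC)c(OC)cc1CC=C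
F5 | step 6 | 4-(2-allyl-4,5-dimethoxyphenoxy)-5-methoxy-4-(methylthio)-5-oxopentanoic acid | COC(=O)C(SC)(CCC(=O)O)Oc1cc(OC)c(OC)cc1CC=C
F6 | step 6 | 4-(2-allyl-4,5-dimethoxyphenoxy)-5-methoxy-4-(methylthio)-5-oxopentanoic pivalic anhydride | COC(=O)C(SC)(CCC(=O)OC(=O)C(C)(C)C)Oc1cc(OC)c(OC)cc1CC=C
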